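## Retrosynthetic overview

1. The route rests on one feature of ring B. C7 carries the acrylate C11(=C13H2)–C12O2Me, the neighbouring C8 carries oxygen, and the two are cis (both β). This homoallylic alcohol is the retron of an aldehyde allylation by a 2-(bromomethyl)enoate, so C7–C8 is cut (CrCl2, step 12). That one bond closes ring B and sets C7, C8 and the C11=C13 methylene together.
2. After the closure: acetate on O8, angelate on O3 through a mixed anhydride, and last the 5α-OOH/C4=C15 unit by Schenck ene reaction of the C4=C5 alkene.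
3. Before the closure: the bromide arm C6–C7=C11(CH2Br) is grown from a C5–CH2CHO arm by acrylate α-anion addition and SN2′ bromination. The aldehyde arm C9–C8HO is the C10 allyl group, unmasked last.
4. Allyl groups on both C5 and C10 could not be told apart. The C5 arm therefore enters at the ester level, using ethoxyacetylide in a Stork–Danheiser transposition. C10 is set by Pd-catalysed decarboxylative allylation and C3 by CBS reduction.
5. Ring order: ring A is bought with 2-methylcyclohexane-1,3-dione; ring B is the only ring formed (step 12).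

Key step: step 12

Numbering: eudesmane numbering is used for all intermediates. Ring A is C1–C5 plus C10, ring B is C5–C10, C14 is the methyl on C10, C15 is the carbon on C4, and C11–C13 are the acrylate carbons. β is the face of C14.

Assumption: the sense of induction in step 4 is taken by analogy with the 2-allyl-2-methylcyclohexanone series, where the (S)-PHOX ligand gives the (S)-ketone. If the vinylogous ester responds in the opposite sense, the antipodal ligand is used.

## Route

Step 1
Reactants: 1 2-methylcyclohexane-1,3-dione; 2 isobutanol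
Product: 3 3-isobutoxy-2-methylcyclohex-2-en-1-one
Conditions: TsOH·H2O (cat.), toluene, Dean–Stark, reflux
Reagents that add atoms: isobutanol, CC(C)CO
Why: Acid-catalysed O-alkylation of the enolised 1,3-dione with azeotropic removal of water (vinylogous ester formation) masks one carbonyl group and leaves the future C10 as the only site of kinetic deprotonation; no stereocentre is formed.

Step 2
Reactants: 3 3-isobutoxy-2-methylcyclohex-2-en-1-one; 4 allyl chloroformate
Product: 5 allyl 4-isobutoxy-3-methyl-2-oxocyclohex-3-ene-1-carboxylate (racemic)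
Conditions: LiN(i-Pr)2 (2.1 equiv), toluene, −78 °C; 4, −78 °C → rt; aq. NH4Cl
Reagents that add atoms: allyl chloroformate, C=CCOC(Cl)=O
Why: Kinetic α′-deprotonation of the vinylogous ester at the future C10 and C-acylation by the chloroformate (crossed Claisen-type acylation) give the β-keto ester, the second equivalent of amide base taking up the more acidic product as it forms; the new stereocentre is racemic and is erased in step 4.

Step 3
Reactants: 5 allyl 4-isobutoxy-3-methyl-2-oxocyclohex-3-ene-1-carboxylate; 6 methyl iodide
Product: 7 allyl 4-isobutoxy-1,3-dimethyl-2-oxocyclohex-3-ene-1-carboxylate (racemic)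
Conditions: MeI, Cs2CO3, MeCN, 50 °C
Reagents that add atoms: methyl iodide, CI
Why: C-alkylation of the stabilised β-keto ester anion with methyl iodide under mild carbonate conditions installs the C14 methyl group; the quaternary centre is racemic, which does not matter because step 4 is stereoablative.

Step 4
Reactants: 7 allyl 4-isobutoxy-1,3-dimethyl-2-oxocyclohex-3-ene-1-carboxylate
Product: 8 (6R)-6-allyl-3-isobutoxy-2,6-dimethylcyclohex-2-en-1-one
Conditions: Pd2(dba)3 (2.5 mol %), (R)-t-BuPHOX (6.25 mol %), toluene, 40 °C
Reagents that add atoms: none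
Why: Decarboxylative asymmetric allylic alkylation (enantioselective Tsuji allylation): zerovalent palladium ionises the allyl ester, CO2 is lost and the achiral enolate recombines with the allyl fragment inside the chiral PHOX–palladium complex, so that the ligand alone sets C10 as R (C14 methyl β), vinylogous esters of this dione being an established substrate class.

Step 5
Reactants: 8 (6R)-6-allyl-3-isobutoxy-2,6-dimethylcyclohex-2-en-1-one; 9 ethoxyacetylene
Product: 12 ethyl 2-[(6R)-6-allyl-2,6-dimethyl-3-oxocyclohex-1-en-1-yl]acetate, via lithium ethoxyacetylide 10 (not isolated), via lithium carbinolate 11 (not isolated)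
Conditions: 9, n-BuLi, THF, −78 °C; 8, −78 → 0 °C; then 1 M aq. HCl, THF, 0 °C → rt
Reagents that add atoms: ethoxyacetylene, C#COCC; water, O
Why: Stork–Danheiser transposition with an acetylide nucleophile: the slim, weakly basic acetylide 10 adds 1,2 to the hindered C5 carbonyl (3-alkoxycyclohexenones carrying a 2-methyl group and a quaternary C6 are known to accept acetylides), and aqueous acid then ionises the carbinol, hydrolyses the enol ether and hydrates the alkoxyalkyne to the ester, all pathways draining into the tetrasubstituted enone 12 as the thermodynamic sink, so that C6–C7 arrive at the ester level, the C10 allyl group stays the only terminal alkene and C10 is not touched.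

Step 6
Reactants: 12 ethyl 2-[(6R)-6-allyl-2,6-dimethyl-3-oxocyclohex-1-en-1-yl]acetate
Product: 13 ethyl 2-[(3R,6R)-6-allyl-3-hydroxy-2,6-dimethylcyclohex-1-en-1-yl]acetate (3α-OH)
Conditions: (S)-Me-CBS oxazaborolidine (20 mol %), catecholborane, toluene, −78 °C; MeOH, then aq. NaHCO3
Reagents that add atoms: none
Why: Corey–Bakshi–Shibata reduction: the (S)-oxazaborolidine binds the ketone with the fully substituted C4=C5 side as the large and C2H2 as the small group and passes hydride to the β face, which should set C3 as R (3α-OH) under reagent control because the remote C10 centre offers no useful bias; catecholborane at −78 °C leaves ester and allyl group alone, and material of the minor C10 series from step 4 becomes a diastereomer that is removed by chromatography.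

Step 7
Reactants: 13 ethyl 2-[(3R,6R)-6-allyl-3-hydroxy-2,6-dimethylcyclohex-1-en-1-yl]acetate; 14 tert-butyldimethylsilyl chloride
Product: 15 ethyl 2-[(3R,6R)-6-allyl-3-(tert-butyldimethylsilyloxy)-2,6-dimethylcyclohex-1-en-1-yl]acetate
Conditions: TBSCl, imidazole, DMF, rt
Reagents that add atoms: tert-butyldimethylsilyl chloride, CC(C)(C)[Si](C)(C)Cl
Why: Standard silylation of a secondary allylic alcohol with retention at C3 (the C–O bond is not broken); the silyl ether shields O3 through the hydride, organoaluminium, bromination, osmylation and chromium steps.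

Step 8
Reactants: 15 ethyl 2-[(3R,6R)-6-allyl-3-(tert-butyldimethylsilyloxy)-2,6-dimethylcyclohex-1-en-1-yl]acetate
Product: 17 2-[(3R,6R)-6-allyl-3-(tert-butyldimethylsilyloxy)-2,6-dimethylcyclohex-1-en-1-yl]acetaldehyde, via aluminium hemiacetal 16 (not isolated)
Conditions: i-Bu2AlH (1.05 equiv), CH2Cl2, −78 °C; MeOH, −78 °C; aq. potassium sodium tartrate
Reagents that add atoms: none
Why: Partial reduction of an ester with one equivalent of i-Bu2AlH: the tetrahedral aluminium hemiacetal 16 persists at −78 °C and gives the aldehyde only on cold protic quench, and the neutral conditions keep the C4=C5 alkene from moving into conjugation with the new aldehyde.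

Step 9
Reactants: 17 2-[(3R,6R)-6-allyl-3-(tert-butyldimethylsilyloxy)-2,6-dimethylcyclohex-1-en-1-yl]acetaldehyde; 18 methyl propiolate
Product: 20 methyl 4-[(3R,6R)-6-allyl-3-(tert-butyldimethylsilyloxy)-2,6-dimethylcyclohex-1-en-1-yl]-3-hydroxy-2-methylidenebutanoate (both C7 epimers), via vinylalane 19 (not isolated)
Conditions: i-Bu2AlH, NMO, THF, 0 °C; 18 (slight excess over hydride), 0 °C; 17, 0 °C → rt; aq. potassium sodium tartrate
Reagents that add atoms: methyl propiolate, C#CC(=O)OC
Why: Vinylalumination, an amine-free equivalent of the Morita–Baylis–Hillman reaction: hydroalumination of methyl propiolate by the i-Bu2AlH–NMO complex places aluminium on the α-carbon (19), which adds 1,2 to the aldehyde and forms C7–C11 without the long exposure to a nucleophilic amine under which 17, acidified at C6 by both the aldehyde and the C4=C5 alkene, could enolise, conjugate or expel the C3 silyloxy group; the C7 carbinol centre forms unselectively and is erased in step 10.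

Step 10
Reactants: 20 methyl 4-[(3R,6R)-6-allyl-3-(tert-butyldimethylsilyloxy)-2,6-dimethylcyclohex-1-en-1-yl]-3-hydroxy-2-methylidenebutanoate; 21 N-bromosuccinimide
Product: 22 methyl (2Z)-4-[(3R,6R)-6-allyl-3-(tert-butyldimethylsilyloxy)-2,6-dimethylcyclohex-1-en-1-yl]-2-(bromomethyl)but-2-enoate
Conditions: NBS, Me2S, CH2Cl2, 0 °C; then 20, 0 °C → rt
Reagents that add atoms: N-bromosuccinimide, O=C1CCC(=O)N1Br
Why: The allylic hydroxyl group is activated by the bromosulfonium reagent made from NBS and Me2S and is displaced by bromide in the SN2′ sense at C13 (the usual conversion of Morita–Baylis–Hillman alcohols into 2-(bromomethyl)enoates), which moves the alkene to C7=C11 with C6 trans to the ester (Z) to avoid A(1,3) strain; no acid is generated, so the allylic silyl ether survives.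

Step 11
Reactants: 22 methyl (2Z)-4-[(3R,6R)-6-allyl-3-(tert-butyldimethylsilyloxy)-2,6-dimethylcyclohex-1-en-1-yl]-2-(bromomethyl)but-2-enoate
Product: 24 methyl (2Z)-2-(bromomethyl)-4-[(3R,6R)-3-(tert-butyldimethylsilyloxy)-2,6-dimethyl-6-(2-oxoethyl)cyclohex-1-en-1-yl]but-2-enoate, via vicinal diol 23 (not isolated)
Conditions: OsO4 (2 mol %), NaIO4, 2,6-lutidine, 1,4-dioxane/H2O 3:1, rt
Reagents that add atoms: sodium periodate, [Na+].[O-]I(=O)(=O)=O; osmium tetroxide (oxygen carrier), O=[Os](=O)(=O)=O
Why: Lemieux–Johnson cleavage: OsO4 selects the only monosubstituted and electronically neutral alkene (C4=C5 is tetrasubstituted and C7=C11 is trisubstituted and electron-poor), NaIO4 cleaves diol 23 to the C8 aldehyde and re-oxidises osmium, and the 2-(bromomethyl)enoate tolerates the neutral aqueous medium just as such bromides do in aqueous Barbier reactions.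

Step 12
Reactants: 24 methyl (2Z)-2-(bromomethyl)-4-[(3R,6R)-3-(tert-butyldimethylsilyloxy)-2,6-dimethyl-6-(2-oxoethyl)cyclohex-1-en-1-yl]but-2-enoate
Product: 27 methyl (3R,7R,8R,10R)-8β-hydroxy-3α-(tert-butyldimethylsilyloxy)eudesma-4,11(13)-dien-12-oate, via allylchromium dichloride 25 (not isolated), via chromium alkoxide 26 (not isolated)
Conditions: CrCl2 (5 equiv), THF, 0.005 M, slow addition of 24, 0 °C → rt; cold pH 7 phosphate buffer
Reagents that add atoms: none
Why: Two CrCl2 (divalent chromium) reduce the C13–Br bond by successive single-electron transfers to the allylchromium dichloride 25 (trivalent chromium), which adds through its γ-carbon C7 to the C8 aldehyde in a closed Zimmerman–Traxler chair made of Cr, O8, C8, C7, C11 and C13 and so gives alkoxide 26 with the C11=C13 methylene in place; this is an intramolecular Nozaki–Hiyama–Kishi (Barbier-type) allylation, the reaction type by which 2-(bromomethyl)enoates and aldehydes are known to give the precursors of cis-fused α-methylene-γ-butyrolactones. Ring B (C5–C6–C7–C8–C9–C10) closes in the 6-exo-trig mode at the carbonyl carbon, helped by the two arms sitting on the adjacent ring A atoms C5 (sp2) and C10 (quaternary). The relative configuration C7/C8 is controlled by the allyl geometry: 25 equilibrates by 1,3-shift of the metal, so that either bromide geometry would serve, and it reacts from the form with C6 cis to C13 and trans to the ester, which puts C6 axial and C9 equatorial on the metal chair and therefore the acrylate and O8 cis on ring B. The sense relative to C10 is controlled by ring A, which forces the C14 methyl group axial on the nascent ring B chair: only the β,β arrangement (C11 equatorial at C7, O8 axial at C8) fits that preferred metal chair, whereas the α,α-cis product needs C9 axial on the metal chair plus C6 cis to the ester and the 7β,8α-trans product needs the latter. The price is a syn-axial O8/C14 contact, which makes the facial sense the least secure element of the step. The step also needs γ- over α-attack (α-attack would mean an eight-membered ring), addition rather than enolisation at C9 or C6 (organochromium reagents are hardly basic) and survival of enoate, silyl ether and C4=C5, and the cold neutral work-up keeps 27 from closing to the 12,8-lactone.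

Step 13
Reactants: 27 methyl 8β-hydroxy-3α-(tert-butyldimethylsilyloxy)eudesma-4,11(13)-dien-12-oate (crude); 28 acetic anhydride
Product: 29 methyl 8β-acetoxy-3α-(tert-butyldimethylsilyloxy)eudesma-4,11(13)-dien-12-oate
Conditions: Ac2O (excess), DMAP, pyridine, CH2Cl2, 0 °C
Reagents that add atoms: acetic anhydride, CC(=O)OC(C)=O
Why: DMAP-catalysed acylation of the axial 8β-alcohol with excess anhydride is run on the crude hydroxy ester so that acyl transfer outruns attack of O8 on C12 (lactonisation); configuration at C8 is retained because only the O–H bond reacts.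

Step 14
Reactants: 29 methyl 8β-acetoxy-3α-(tert-butyldimethylsilyloxy)eudesma-4,11(13)-dien-12-oate
Product: 30 methyl 8β-acetoxy-3α-hydroxyeudesma-4,11(13)-dien-12-oate
Conditions: HF·pyridine, pyridine, THF, 0 °C → rt
Reagents that add atoms: none
Why: Fluoride-induced cleavage of the silyl ether driven by the Si–F bond; pyridine-buffered HF is not basic enough to hydrolyse or shift the acetate or to add to the acrylate and not acidic enough to ionise the allylic C3–O bond, so C3 stays R.

Step 15
Reactants: 30 methyl 8β-acetoxy-3α-hydroxyeudesma-4,11(13)-dien-12-oate; 31 angelic acid; 32 2,4,6-trichlorobenzoyl chloride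
Product: 34 methyl 8β-acetoxy-3α-angeloyloxyeudesma-4,11(13)-dien-12-oate, via mixed anhydride 33 (not isolated)
Conditions: 31, 32, Et3N, toluene, rt; then 30, 75 °C
Reagents that add atoms: angelic acid, C/C=C(/C)C(=O)O
Why: Yamaguchi-type esterification through the mixed anhydride 33 without nucleophilic catalyst: the alcohol attacks the less hindered angeloyl carbonyl group, C3 is retained because its C–O bond is not broken, and the absence of acid chloride, DMAP and strong acid avoids Z to E isomerisation of the angelate to the tiglate.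

Step 16
Reactants: 34 methyl 8β-acetoxy-3α-angeloyloxyeudesma-4,11(13)-dien-12-oate; 35 dioxygen
Product: 36 methyl (3R,5S,7R,8R,10R)-8β-acetoxy-3α-angeloyloxy-5α-hydroperoxyeudesma-4(15),11(13)-dien-12-oate (CNP0116769.2)
Conditions: O2, tetraphenylporphyrin (cat.), CH2Cl2, visible light, −20 °C; no reductive work-up
Reagents that add atoms: dioxygen, O=O
Why: Schenck ene reaction: singlet oxygen reacts only with the electron-rich tetrasubstituted C4=C5 alkene (acrylate and angelate alkenes are electron-poor), it should approach from the α face because the β face is screened by the axial C14 methyl group and the axial 8β-acetate, and on that face only the C15 methyl group offers a C–H bond aligned with the π system (C3 has no α-hydrogen, C10 has none at all and H6α is equatorial), so that oxygen binds to C5, hydrogen leaves C15 and the alkene moves to C4=C15, which sets C5 as S (5α-OOH, trans to C14).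

## Compound list

1 | 2-methylcyclohexane-1,3-dione | CC1C(=O)CCCC1=O | starting material
2 | isobutanol (2-methylpropan-1-ol) | CC(C)CO | starting material
3 | 3-isobutoxy-2-methylcyclohex-2-en-1-one | CC1=C(OCC(C)C)CCCC1=O | intermediate
4 | allyl chloroformate | C=CCOC(Cl)=O | starting material
5 | allyl 4-isobutoxy-3-methyl-2-oxocyclohex-3-ene-1-carboxylate (racemic) | C=CCOC(=O)C1CCC(OCC(C)C)=C(C)C1=O | intermediate
6 | methyl iodide | CI | starting material
7 | allyl 4-isobutoxy-1,3-dimethyl-2-oxocyclohex-3-ene-1-carboxylate (racemic) | C=CCOC(=O)C1(C)CCC(OCC(C)C)=C(C)C1=O | intermediate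
8 | (6R)-6-allyl-3-isobutoxy-2,6-dimethylcyclohex-2-en-1-one | C=CC[C@@]1(C)CCC(OCC(C)C)=C(C)C1=O | intermediate
9 | ethoxyacetylene | C#COCC | starting material
10 | lithium ethoxyacetylide | [Li]C#COCC | intermediate
11 | lithium (6R)-6-allyl-1-(ethoxyethynyl)-3-isobutoxy-2,6-dimethylcyclohex-2-en-1-olate (both C1 epimers) | C=CC[C@@]1(C)CCC(OCC(C)C)=C(C)C1(O[Li])C#COCC | intermediate
12 | ethyl 2-[(6R)-6-allyl-2,6-dimethyl-3-oxocyclohex-1-en-1-yl]acetate | CCOC(=O)CC1=C(C)C(=O)CC[C@]1(C)CC=C | intermediate
13 | ethyl 2-[(3R,6R)-6-allyl-3-hydroxy-2,6-dimethylcyclohex-1-en-1-yl]acetate | CCOC(=O)CC1=C(C)[C@H](O)CC[C@]1(C)CC=C | intermediate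
14 | tert-butyldimethylsilyl chloride | CC(C)(C)[Si](C)(C)Cl | starting material
15 | ethyl 2-[(3R,6R)-6-allyl-3-(tert-butyldimethylsilyloxy)-2,6-dimethylcyclohex-1-en-1-yl]acetate | CCOC(=O)CC1=C(C)[C@H](O[Si](C)(C)C(C)(C)C)CC[C@]1(C)CC=C | intermediate
16 | diisobutylaluminium hemiacetal of ester 15 | CCOC(O[Al](CC(C)C)CC(C)C)CC1=C(C)[C@H](O[Si](C)(C)C(C)(C)C)CC[C@]1(C)CC=C | intermediate
17 | 2-[(3R,6R)-6-allyl-3-(tert-butyldimethylsilyloxy)-2,6-dimethylcyclohex-1-en-1-yl]acetaldehyde | O=CCC1=C(C)[C@H](O[Si](C)(C)C(C)(C)C)CC[C@]1(C)CC=C | intermediate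
18 | methyl propiolate | C#CC(=O)OC | starting material
19 | methyl 2-(diisobutylalumanyl)acrylate | C=C(C(=O)OC)[Al](CC(C)C)CC(C)C | intermediate
20 | methyl 4-[(3R,6R)-6-allyl-3-(tert-butyldimethylsilyloxy)-2,6-dimethylcyclohex-1-en-1-yl]-3-hydroxy-2-methylidenebutanoate (both C7 epimers) | C=C(C(=O)OC)C(O)CC1=C(C)[C@H](O[Si](C)(C)C(C)(C)C)CC[C@]1(C)CC=C | intermediate
21 | N-bromosuccinimide | O=C1CCC(=O)N1Br | starting material
22 | methyl (2Z)-4-[(3R,6R)-6-allyl-3-(tert-butyldimethylsilyloxy)-2,6-dimethylcyclohex-1-en-1-yl]-2-(bromomethyl)but-2-enoate | BrC/C(C(=O)OC)=C\CC1=C(C)[C@H](O[Si](C)(C)C(C)(C)C)CC[C@]1(C)CC=C | intermediate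
23 | methyl (2Z)-2-(bromomethyl)-4-[(3R,6R)-3-(tert-butyldimethylsilyloxy)-6-(2,3-dihydroxypropyl)-2,6-dimethylcyclohex-1-en-1-yl]but-2-enoate (both carbinol epimers) | BrC/C(C(=O)OC)=C\CC1=C(C)[C@H](O[Si](C)(C)C(C)(C)C)CC[C@]1(C)CC(O)CO | intermediate
24 | methyl (2Z)-2-(bromomethyl)-4-[(3R,6R)-3-(tert-butyldimethylsilyloxy)-2,6-dimethyl-6-(2-oxoethyl)cyclohex-1-en-1-yl]but-2-enoate | BrC/C(C(=O)OC)=C\CC1=C(C)[C@H](O[Si](C)(C)C(C)(C)C)CC[C@]1(C)CC=O | intermediate
25 | allylchromium dichloride from 24 (THF-solvated, trivalent chromium on C13) | Cl[Cr](Cl)C/C(C(=O)OC)=C\CC1=C(C)[C@H](O[Si](C)(C)C(C)(C)C)CC[C@]1(C)CC=O | intermediate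
26 | dichlorochromium 8β-alkoxide of 27 | C=C(C(=O)OC)[C@H]1CC2=C(C)[C@H](O[Si](C)(C)C(C)(C)C)CC[C@]2(C)C[C@H]1O[Cr](Cl)Cl | intermediate
27 | methyl (3R,7R,8R,10R)-8β-hydroxy-3α-(tert-butyldimethylsilyloxy)eudesma-4,11(13)-dien-12-oate | C=C(C(=O)OC)[C@H]1CC2=C(C)[C@H](O[Si](C)(C)C(C)(C)C)CC[C@]2(C)C[C@H]1O | intermediate
28 | acetic anhydride | CC(=O)OC(C)=O | starting material
29 | methyl 8β-acetoxy-3α-(tert-butyldimethylsilyloxy)eudesma-4,11(13)-dien-12-oate | C=C(C(=O)OC)[C@H]1CC2=C(C)[C@H](O[Si](C)(C)C(C)(C)C)CC[C@]2(C)C[C@H]1OC(C)=O | intermediate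
30 | methyl 8β-acetoxy-3α-hydroxyeudesma-4,11(13)-dien-12-oate | C=C(C(=O)OC)[C@H]1CC2=C(C)[C@H](O)CC[C@]2(C)C[C@H]1OC(C)=O | intermediate
31 | angelic acid, (Z)-2-methylbut-2-enoic acid | C/C=C(/C)C(=O)O | starting material
32 | 2,4,6-trichlorobenzoyl chloride | O=C(Cl)c1c(Cl)cc(Cl)cc1Cl | starting material
33 | angelic 2,4,6-trichlorobenzoic anhydride | C/C=C(/C)C(=O)OC(=O)c1c(Cl)cc(Cl)cc1Cl | intermediate
34 | methyl 8β-acetoxy-3α-angeloyloxyeudesma-4,11(13)-dien-12-oate | C=C(C(=O)OC)[C@H]1CC2=C(C)[C@H](OC(=O)/C(C)=C\C)CC[C@]2(C)C[C@H]1OC(C)=O | intermediate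
35 | dioxygen | O=O | starting material
36 | methyl (3R,5S,7R,8R,10R)-8β-acetoxy-3α-angeloyloxy-5α-hydroperoxyeudesma-4(15),11(13)-dien-12-oate | C=C(C(=O)OC)[C@H]1C[C@@]2(OO)C(=C)[C@H](OC(=O)/C(C)=C\C)CC[C@]2(C)C[C@H]1OC(C)=O | target

## Step count and risks

Total step count: 16. Longest linear sequence: 16 steps (1 → 36).

**Step 12.** The risk is loss of stereocontrol in the ring closure.
- The syn-axial O8/C14 contact may let the trans-diequatorial chair or the α,α-cis chair compete, eroding the C7/C8 configuration relative to C10.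
- The fallback separates ring closure from stereocontrol. It sets out from 24 and comes back at 27.
- The CrCl2 closure is run as before, and the whole mixture of ring-closed C7/C8 isomers, methyl 8-hydroxy-3α-(tert-butyldimethylsilyloxy)eudesma-4,11(13)-dien-12-oate F1, is oxidised with Dess–Martin periodinane (NaHCO3, CH2Cl2).
- The ketone is left only briefly with Et3N so that C7 settles with the acrylate equatorial. Longer contact could move C11=C13 into conjugation. This should give methyl 3α-(tert-butyldimethylsilyloxy)-8-oxoeudesma-4,11(13)-dien-12-oate F2.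
- Reduction with catecholborane and the (S)-Me-CBS oxazaborolidine treats C7 as the large side. The axial C14 methyl group also blocks the β face, so hydride should arrive from the α face and give 27.

**Step 16.** The risk is approach of singlet oxygen from the wrong face or regiochemical leakage.
- The pseudoaxial 3α-acyloxy group lies on the α face and may repel the incoming oxygen. That would open β-face pathways leading to a 5β- or a 4-hydroperoxide.
- The fallback reverses the order of acylation and oxygenation. A free 3α-hydroxyl group, held pseudoaxial by A(1,2) strain with C15, then attracts singlet oxygen to the α face by hydrogen bonding (hydroxyl-directed ene reaction in a non-polar solvent). It sets out from 30 and comes back at 36.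
- Photooxygenation of 30 (O2, tetraphenylporphyrin, CH2Cl2, light) should give methyl 8β-acetoxy-5α-hydroperoxy-3α-hydroxyeudesma-4(15),11(13)-dien-12-oate F3.
- The more acidic and sterically remote OOH group is silylated selectively (Et3SiCl, 1 equiv, imidazole, −40 °C) to methyl 8β-acetoxy-3α-hydroxy-5α-(triethylsilylperoxy)eudesma-4(15),11(13)-dien-12-oate F4.
- Esterification with anhydride 33 as in step 15 gives methyl 8β-acetoxy-3α-angeloyloxy-5α-(triethylsilylperoxy)eudesma-4(15),11(13)-dien-12-oate F5, and buffered HF·pyridine frees 36.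

**Step 9.** The risk lies in the fragile aldehyde 17.
- Enolisation at C6, migration of C4=C5 into conjugation and vinylogous loss of the silyloxy group may compete with a slow addition of the vinylalane.
- The fallback replaces the acrylate α-metal reagent by a fast low-temperature aldol reaction of a masked acrylate, followed by Hofmann-type elimination. It sets out from 17 and comes back at 20.
- The lithium enolate of methyl 3-(dimethylamino)propanoate (LiN(i-Pr)2, THF, −78 °C) is treated with 17. This should give methyl 4-[(3R,6R)-6-allyl-3-(tert-butyldimethylsilyloxy)-2,6-dimethylcyclohex-1-en-1-yl]-2-[(dimethylamino)methyl]-3-hydroxybutanoate F6.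
- Methyl iodide in MeOH gives the corresponding trimethylammonium iodide, [4-[(3R,6R)-6-allyl-3-(tert-butyldimethylsilyloxy)-2,6-dimethylcyclohex-1-en-1-yl]-3-hydroxy-2-(methoxycarbonyl)butyl]trimethylammonium iodide F7.
- NaHCO3 in aqueous THF eliminates the amine to give 20.

## Further compounds

F1 | step 12 | methyl 8-hydroxy-3α-(tert-butyldimethylsilyloxy)eudesma-4,11(13)-dien-12-oate (mixture of C7 and C8 isomers) | C=C(C(=O)OC)C1CC2=C(C)[C@H](O[Si](C)(C)C(C)(C)C)CC[C@]2(C)CC1O
F2 | step 12 | methyl 3α-(tert-butyldimethylsilyloxy)-8-oxoeudesma-4,11(13)-dien-12-oate (7β-acrylate) | C=C(C(=O)OC)[C@H]1CC2=C(C)[C@H](O[Si](C)(C)C(C)(C)C)CC[C@]2(C)CC1=O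
F3 | step 16 | methyl 8β-acetoxy-5α-hydroperoxy-3α-hydroxyeudesma-4(15),11(13)-dien-12-oate | C=C(C(=O)OC)[C@H]1C[C@@]2(OO)C(=C)[C@H](O)CC[C@]2(C)C[C@H]1OC(C)=O
F4 | step 16 | methyl 8β-acetoxy-3α-hydroxy-5α-(triethylsilylperoxy)eudesma-4(15),11(13)-dien-12-oate | C=C(C(=O)OC)[C@H]1C[C@@]2(OO[Si](CC)(CC)CC)C(=C)[C@H](O)CC[C@]2(C)C[C@H]1OC(C)=O
F5 | step 16 | methyl 8β-acetoxy-3α-angeloyloxy-5α-(triethylsilylperoxy)eudesma-4(15),11(13)-dien-12-oate | C=C(C(=O)OC)[C@H]1C[C@@]2(OO[Si](CC)(CC)CC)C(=C)[C@H](OC(=O)/C(C)=C\C)CC[C@]2(C)C[C@H]1OC(C)=O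
F6 | step 9 | methyl 4-[(3R,6R)-6-allyl-3-(tert-butyldimethylsilyloxy)-2,6-dimethylcyclohex-1-en-1-yl]-2-[(dimethylamino)methyl]-3-hydroxybutanoate (diastereomer mixture) | CN(C)CC(C(=O)OC)C(O)CC1=C(C)[C@H](O[Si](C)(C)C(C)(C)C)CC[C@]1(C)CC=C
F7 | step 9 | [4-[(3R,6R)-6-allyl-3-(tert-butyldimethylsilyloxy)-2,6-dimethylcyclohex-1-en-1-yl]-3-hydroxy-2-(methoxycarbonyl)butyl]trimethylammonium iodide | C[N+](C)(C)CC(C(=O)OC)C(O)CC1=C(C)[C@H](O[Si](C)(C)C(C)(C)C)CC[C@]1(C)CC=C.[I-]
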